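Numbering: ring C (pyrrole) N4–C3–C2–C1–C9a. Ring A (azepine) N4–C5–C6–C7–C8=C9–C9a. Ring B C9–C9a–C1–C12–C11–C10 (ethyl on C10). Ring D (fused lactone) O–C11–C12–C13(CH3)–C14. Ring E (lactone on C3) O–C18–C19–C20(CH3)–C21.
Retrosynthetic cuts, in order: O–C21 and C18–H (ring E), C3–C18, C13–CH3, C1–C12 (ring B), C12=C13 (ring D), then N4–C5 together with C9–C9a (ring A), and finally C8–C9 (ketone synthesis) and C10–C11 (aldol).
Enabling feature: ring A meets ring C only along the N4–C9a edge. In parent pyrrole these two neighbouring atoms carry the acidic N–H and the most easily palladated C–H. The strap C5–C9 ends in one sp3 and one sp2 carbon, which can be armed orthogonally as a primary chloride and a Z-enol triflate. One pot therefore welds pyrrole itself onto an acyclic aldol product in a formal (5+2) annulation and fixes C8=C9.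
Forward order: acyclic chain, then ring A on ring C (step 7), ring D (metathesis), ring B (conjugate addition hinged on the new C9–C9a bond), ring E. The helpers (OTf, Cl, silyl ether, propenyl CH3CH=, C18 ketone level) leave on the way.
Stereochemistry: C10 and C11 come from an auxiliary-controlled syn aldol. C12 is set by the tether, since only the cis fusion is reachable. C13 comes from convex-face enolate methylation, C20 from an (R)-methylsuccinate half-ester, and C18 from a reagent-controlled ketone reduction.

Key step: step 7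

Remark: in this numbering the SMILES is read as 10S,11R,12S,13R,18R,20R. That means H-11/H-12 cis, ethyl trans to O-11 on ring B, 13-methyl trans to C1 on ring D, and the two substituents of ring E cis. All compounds marked as starting materials are taken as catalogue chemicals.

Step 1
Reactants: 1 (R)-4-benzyl-1,3-oxazolidin-2-one; 2 butanoyl chloride
Product: 3 (R)-4-benzyl-3-butanoyl-1,3-oxazolidin-2-one
Conditions: Et3N, 4-(dimethylamino)pyridine (cat.), CH2Cl2, 0 °C to rt
Reagents that add atoms: none
Why: N-acylation of the oxazolidinone by the acid chloride under nucleophilic catalysis is a standard imide formation that touches no stereocentre.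

Step 2
Reactants: 3 (R)-4-benzyl-3-butanoyl-1,3-oxazolidin-2-one; 4 (E)-but-2-enal
Product: 6 (4R)-4-benzyl-3-[(2R,3S,4E)-2-ethyl-3-hydroxyhex-4-enoyl]-1,3-oxazolidin-2-one, via Z-boron enolate 5 (not isolated)
Conditions: n-Bu2BOTf, Et3N, CH2Cl2, 0 °C; 4, −78 to 0 °C; H2O2, MeOH, pH 7 buffer
Reagents that add atoms: none
Why: Evans syn-aldol reaction: the Z-boron enolate adds through a closed chair transition state on the enolate face remote from the benzyl group, which sets C10 and C11 in the syn relationship and the absolute sense (2R,3S in the acyl chain) that the target needs.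

Step 3
Reactants: 6 (4R)-4-benzyl-3-[(2R,3S,4E)-2-ethyl-3-hydroxyhex-4-enoyl]-1,3-oxazolidin-2-one
Product: 7 (2R,3S,4E)-2-ethyl-3-hydroxy-N-methoxy-N-methylhex-4-enamide
Conditions: MeONHMe·HCl, AlMe3, CH2Cl2, −10 °C to rt; aq. potassium sodium tartrate
Reagents that add atoms: N,O-dimethylhydroxylamine hydrochloride, CNOC.Cl
Why: Aluminium amide transamidation to the Weinreb amide is assisted by the free β-hydroxyl group, releases the auxiliary and should not epimerise the α-centre C10.

Step 4
Reactants: 7 (2R,3S,4E)-2-ethyl-3-hydroxy-N-methoxy-N-methylhex-4-enamide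
Product: 8 (2R,3S,4E)-3-(tert-butyldimethylsilyloxy)-2-ethyl-N-methoxy-N-methylhex-4-enamide
Conditions: TBSOTf, 2,6-lutidine, CH2Cl2, −78 to 0 °C
Reagents that add atoms: tert-butyldimethylsilyl trifluoromethanesulfonate, CC(C)(C)[Si](C)(C)OS(=O)(=O)C(F)(F)F
Why: Silyl ether formation masks the allylic C11 hydroxyl for the Grignard, amide-base and hot carbonate steps without touching either stereocentre.

Step 5
Reactants: 8 (2R,3S,4E)-3-(tert-butyldimethylsilyloxy)-2-ethyl-N-methoxy-N-methylhex-4-enamide; 9 1-bromo-4-chlorobutane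
Product: 11 (6R,7S,8E)-7-(tert-butyldimethylsilyloxy)-1-chloro-6-ethyldec-8-en-5-one, via 4-chlorobutylmagnesium bromide 10 (not isolated)
Conditions: 9, Mg, THF, rt; then 8, THF, 0 °C; aq. NH4Cl
Reagents that add atoms: none
Why: Grignard addition to a Weinreb amide stops at the chelated tetrahedral adduct and gives only the ketone on work-up, while the primary chloride is too slow an electrophile to be attacked by the reagent at this temperature.

Step 6
Reactants: 11 (6R,7S,8E)-7-(tert-butyldimethylsilyloxy)-1-chloro-6-ethyldec-8-en-5-one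
Product: 13 (4Z,6R,7S,8E)-7-(tert-butyldimethylsilyloxy)-1-chloro-6-ethyldeca-4,8-dien-5-yl trifluoromethanesulfonate, via potassium Z-enolate 12 (not isolated)
Conditions: KN(SiMe3)2 (1.0 equiv), THF/DMPU, −78 °C; PhNTf2, −78 to −20 °C
Reagents that add atoms: N-phenylbis(trifluoromethanesulfonimide), O=S(=O)(N(c1ccccc1)S(=O)(=O)C(F)(F)F)C(F)(F)F
Why: Kinetic enolisation followed by O-sulfonylation (enol triflate formation): the bulky base removes a proton from the unhindered C8 methylene and not from the branched C10, the branched α' substituent favours the Z(O)-enolate, and triflation freezes both the C8=C9 position and the geometry with oxygen cis to C7.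

Step 7
Reactants: 13 (4Z,6R,7S,8E)-7-(tert-butyldimethylsilyloxy)-1-chloro-6-ethyldeca-4,8-dien-5-yl trifluoromethanesulfonate; 14 pyrrole
Product: 16 9-[(3S,4S,5E)-4-(tert-butyldimethylsilyloxy)hept-5-en-3-yl]-6,7-dihydro-5H-pyrrolo[1,2-a]azepine, via N-alkylated pyrrole enol triflate 15 (not isolated)
Conditions: 14 (3 equiv), Pd(OAc)2 (10 mol %), PPh3 (20 mol %), Cs2CO3 (3 equiv), n-Bu4NI (0.5 equiv), pivalic acid (30 mol %), DMF (0.01 M), 60 then 100 °C
Reagents that add atoms: none
Why: The pyrrole nitrogen, deprotonated by Cs2CO3, displaces the primary chloride in an n-Bu4NI-assisted SN2 reaction (N4–C5) while zerovalent palladium inserts into the C9–OTf bond with retention; carbonate/pivalate-assisted palladation of the neighbouring α-C–H (C9a–H) and reductive elimination then give C9–C9a, and the opposite order of the two events converges on the same product. The closest known reaction type is the domino N-alkylation/palladium-catalysed intramolecular direct C–H arylation of azoles with halides that carry a second, aryl-bound halogen, run here with an alkenyl triflate as in Heck-type alkenylations of pyrroles. Only ring A is closed: the N-alkylation is intermolecular and the seven-membered ring closes in the C–C step through an eight-membered palladacycle (by 7-exo-tet N-alkylation if the C–C coupling comes first). No stereocentre is created; the position of C8=C9 and the geometry that the ring requires are copied from the Z-enol triflate, and C10 and C11 are spectators because neither C–H is acidic towards carbonate. The step needs N- over C-alkylation (dissociated caesium salt in DMF), α- over β-palladation (intrinsic α preference reinforced by the short tether) and orthogonality of the two electrophilic termini (a primary alkyl chloride is inert to zerovalent palladium ligated by PPh3, an enol triflate is inert to SN2). Excess pyrrole and high dilution should suppress a second alkenylation at the free C3–H.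

Step 8
Reactants: 16 9-[(3S,4S,5E)-4-(tert-butyldimethylsilyloxy)hept-5-en-3-yl]-6,7-dihydro-5H-pyrrolo[1,2-a]azepine
Product: 17 (2E,4S,5S)-5-(6,7-dihydro-5H-pyrrolo[1,2-a]azepin-9-yl)hept-2-en-4-ol
Conditions: n-Bu4NF, THF, 0 °C to rt
Reagents that add atoms: none
Why: Fluoride-induced desilylation is essentially neutral and therefore spares the acid-sensitive 2-alkenylpyrrole and both stereocentres.

Step 9
Reactants: 17 (2E,4S,5S)-5-(6,7-dihydro-5H-pyrrolo[1,2-a]azepin-9-yl)hept-2-en-4-ol; 18 acryloyl chloride
Product: 19 (2E,4S,5S)-5-(6,7-dihydro-5H-pyrrolo[1,2-a]azepin-9-yl)hept-2-en-4-yl prop-2-enoate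
Conditions: Et3N, CH2Cl2, −20 to 0 °C
Reagents that add atoms: none
Why: Base-mediated O-acylation of the secondary allylic alcohol proceeds with retention at C11 and installs C13 and C14 of ring D.

Step 10
Reactants: 19 (2E,4S,5S)-5-(6,7-dihydro-5H-pyrrolo[1,2-a]azepin-9-yl)hept-2-en-4-yl prop-2-enoate
Product: 20 (5S)-5-[(1S)-1-(6,7-dihydro-5H-pyrrolo[1,2-a]azepin-9-yl)propyl]furan-2(5H)-one
Conditions: second-generation Grubbs catalyst RuCl2(=CHPh)(PCy3)(H2IMes) (5 mol %), CH2Cl2 (0.005 M), reflux
Reagents that add atoms: none
Why: Ring-closing metathesis of the acrylate and propenyl groups gives the butenolide (ring D, C12=C13) with loss of propene, while the trisubstituted ring-A alkene C8=C9 is too hindered to engage the catalyst.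

Step 11
Reactants: 20 (5S)-5-[(1S)-1-(6,7-dihydro-5H-pyrrolo[1,2-a]azepin-9-yl)propyl]furan-2(5H)-one
Product: 22 13-demethyl tetracyclic lactone (rings A to D; H-11/H-12 cis; ethyl trans to O-11), via aluminium enolate 21 (not isolated)
Conditions: EtAlCl2 (2 equiv), CH2Cl2 (0.005 M), −78 to −20 °C; aq. NaHCO3/potassium sodium tartrate
Reagents that add atoms: none
Why: Lewis acid-promoted intramolecular Friedel–Crafts-type conjugate addition of the pyrrole β-carbon C1 to the butenolide (six-membered ring B, exo at the acceptor), in which the short C9–C10–C11 link lets C1 reach C12 only on the lactone face that bears C10, so that C11 dictates the cis ring fusion, and in which EtAlCl2 also consumes the released proton as ethane so that no Brønsted acid can shift C8=C9.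

Step 12
Reactants: 22 13-demethyl tetracyclic lactone (rings A to D)
Product: 24 (10S,11R,12S,13R)-tetracyclic lactone (rings A to D; 13-methyl trans to C1; C3–H free), via lithium enolate 23 (not isolated)
Conditions: LiN(i-Pr)2, THF, −78 °C; MeI, −78 to −40 °C
Reagents that add atoms: iodomethane, CI
Why: Lactone enolate alkylation: iodomethane approaches the cup-shaped cis-fused B/D system from its convex face (the face of H-11 and H-12), which places the C13 methyl group trans to C1 as in the target.

Step 13
Reactants: 25 (2R)-4-(tert-butoxy)-2-methyl-4-oxobutanoic acid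
Product: 26 4-tert-butyl 1-methyl (2R)-2-methylbutanedioate
Conditions: MeI, K2CO3, DMF, rt
Reagents that add atoms: iodomethane, CI
Why: Carboxylate O-alkylation gives the mixed diester under conditions too mild to enolise the adjacent stereocentre (the future C20).

Step 14
Reactants: 26 4-tert-butyl 1-methyl (2R)-2-methylbutanedioate
Product: 27 methyl (2R)-4-chloro-2-methyl-4-oxobutanoate
Conditions: SOCl2, rt
Reagents that add atoms: thionyl chloride, O=S(Cl)Cl
Why: Thionyl chloride converts a tert-butyl ester directly into the acid chloride through acid-induced loss of the tert-butyl cation whereas the methyl ester is inert, and the stereocentre is safe because it is β to the reacting carbonyl group.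

Step 15
Reactants: 24 (10S,11R,12S,13R)-tetracyclic lactone (rings A to D); 27 methyl (2R)-4-chloro-2-methyl-4-oxobutanoate
Product: 28 (10S,11R,12S,13R,20R)-3-acylated tetracycle (C18 ketone; C21 methyl ester)
Conditions: Et2AlCl (2.2 equiv), CH2Cl2, −20 °C; 27, −20 to 0 °C
Reagents that add atoms: none
Why: Dialkylaluminium chloride-mediated Friedel–Crafts acylation takes place at C3, the only free and most nucleophilic α-position of the pyrrole, and the aluminium alkyl removes the HCl that would otherwise endanger C8=C9.

Step 16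
Reactants: 28 (10S,11R,12S,13R,20R)-3-acylated tetracycle
Product: 30 CNP0324368.1 (10S,11R,12S,13R,18R,20R), via hydroxy ester 29 (not isolated)
Conditions: (S)-Me-CBS oxazaborolidine [(S)-1-methyl-3,3-diphenyltetrahydro-1H,3H-pyrrolo[1,2-c][1,3,2]oxazaborole] (0.3 equiv), catecholborane, toluene, −60 to −30 °C; MeOH, aq. NaHCO3; 1,8-diazabicyclo[5.4.0]undec-7-ene (0.1 equiv), CH2Cl2, rt
Reagents that add atoms: none
Why: Corey–Bakshi–Shibata reduction treats the pyrrolyl group as the large and the CH2 group as the small ketone substituent, so that the (S)-catalyst should deliver hydride to give the (18R)-carbinol under reagent control, and attack of this hydroxyl on the methyl ester then closes ring E with retention, the 18,20-cis relationship following from the independently fixed C20.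

Compound list
1 | (R)-4-benzyl-1,3-oxazolidin-2-one | O=C1OC[C@@H](Cc2ccccc2)N1 | starting material
2 | butanoyl chloride | CCCC(=O)Cl | starting material
3 | (R)-4-benzyl-3-butanoyl-1,3-oxazolidin-2-one | CCCC(=O)N1[C@H](Cc2ccccc2)COC1=O | intermediate
4 | (E)-but-2-enal | C/C=C/C=O | starting material
5 | Z-boron enolate of 3 (dibutylboryl) | CC/C=C(\OB(CCCC)CCCC)N1[C@H](Cc2ccccc2)COC1=O | intermediate
6 | (4R)-4-benzyl-3-[(2R,3S,4E)-2-ethyl-3-hydroxyhex-4-enoyl]-1,3-oxazolidin-2-one | CC[C@@H](C(=O)N1[C@H](Cc2ccccc2)COC1=O)[C@@H](O)/C=C/C | intermediate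
7 | (2R,3S,4E)-2-ethyl-3-hydroxy-N-methoxy-N-methylhex-4-enamide | CC[C@@H](C(=O)N(C)OC)[C@@H](O)/C=C/C | intermediate
8 | (2R,3S,4E)-3-(tert-butyldimethylsilyloxy)-2-ethyl-N-methoxy-N-methylhex-4-enamide | CC[C@@H](C(=O)N(C)OC)[C@@H](O[Si](C)(C)C(C)(C)C)/C=C/C | intermediate
9 | 1-bromo-4-chlorobutane | ClCCCCBr | starting material
10 | 4-chlorobutylmagnesium bromide | ClCCCC[Mg]Br | intermediate
11 | (6R,7S,8E)-7-(tert-butyldimethylsilyloxy)-1-chloro-6-ethyldec-8-en-5-one | CC[C@@H](C(=O)CCCCCl)[C@@H](O[Si](C)(C)C(C)(C)C)/C=C/C | intermediate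
12 | potassium Z-enolate of 11 (C8=C9) | CC[C@@H](/C([O-])=C/CCCCl)[C@@H](O[Si](C)(C)C(C)(C)C)/C=C/C.[K+] | intermediate
13 | (4Z,6R,7S,8E)-7-(tert-butyldimethylsilyloxy)-1-chloro-6-ethyldeca-4,8-dien-5-yl trifluoromethanesulfonate | CC[C@@H](/C(OS(=O)(=O)C(F)(F)F)=C/CCCCl)[C@@H](O[Si](C)(C)C(C)(C)C)/C=C/C | intermediate
14 | pyrrole | c1cc[nH]c1 | starting material
15 | N-alkylated pyrrole enol triflate (N4–C5 formed; C9–OTf intact) | CC[C@@H](/C(OS(=O)(=O)C(F)(F)F)=C/CCCn1cccc1)[C@@H](O[Si](C)(C)C(C)(C)C)/C=C/C | intermediate
16 | 9-[(3S,4S,5E)-4-(tert-butyldimethylsilyloxy)hept-5-en-3-yl]-6,7-dihydro-5H-pyrrolo[1,2-a]azepine | CC[C@@H](C1=CCCCn2cccc12)[C@@H](O[Si](C)(C)C(C)(C)C)/C=C/C | intermediate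
17 | (2E,4S,5S)-5-(6,7-dihydro-5H-pyrrolo[1,2-a]azepin-9-yl)hept-2-en-4-ol | CC[C@@H](C1=CCCCn2cccc12)[C@@H](O)/C=C/C | intermediate
18 | acryloyl chloride | C=CC(=O)Cl | starting material
19 | (2E,4S,5S)-5-(6,7-dihydro-5H-pyrrolo[1,2-a]azepin-9-yl)hept-2-en-4-yl prop-2-enoate | CC[C@@H](C1=CCCCn2cccc12)[C@@H](OC(=O)C=C)/C=C/C | intermediate
20 | (5S)-5-[(1S)-1-(6,7-dihydro-5H-pyrrolo[1,2-a]azepin-9-yl)propyl]furan-2(5H)-one | CC[C@@H](C1=CCCCn2cccc12)[C@@H]1C=CC(=O)O1 | intermediate
21 | dichloroaluminium enolate of 22 | CC[C@H]1C2=CCCCn3ccc(c32)[C@H]2[C@@H]1OC(O[Al](Cl)Cl)=C2 | intermediate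
22 | 13-demethyl tetracyclic lactone (rings A to D; H-11/H-12 cis; ethyl trans to O-11) | CC[C@H]1C2=CCCCn3ccc(c32)[C@H]2[C@@H]1OC(=O)C2 | intermediate
23 | lithium enolate of 22 | CC[C@H]1C2=CCCCn3ccc(c32)[C@H]2[C@@H]1OC([O-])=C2.[Li+] | intermediate
24 | (10S,11R,12S,13R)-tetracyclic lactone (rings A to D; C3–H free) | CC[C@H]1C2=CCCCn3ccc(c32)[C@H]2[C@@H]1OC(=O)[C@@H]2C | intermediate
25 | (2R)-4-(tert-butoxy)-2-methyl-4-oxobutanoic acid | CC(C)(C)OC(=O)C[C@@H](C)C(=O)O | starting material
26 | 4-tert-butyl 1-methyl (2R)-2-methylbutanedioate | CC(C)(C)OC(=O)C[C@@H](C)C(=O)OC | intermediate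
27 | methyl (2R)-4-chloro-2-methyl-4-oxobutanoate | ClC(=O)C[C@@H](C)C(=O)OC | intermediate
28 | (10S,11R,12S,13R,20R)-3-acylated tetracycle (C18 ketone; C21 methyl ester) | CC[C@H]1C2=CCCCn3c(C(=O)C[C@@H](C)C(=O)OC)cc(c32)[C@H]2[C@@H]1OC(=O)[C@@H]2C | intermediate
29 | (18R,20R)-hydroxy ester | CC[C@H]1C2=CCCCn3c([C@H](O)C[C@@H](C)C(=O)OC)cc(c32)[C@H]2[C@@H]1OC(=O)[C@@H]2C | intermediate
30 | CNP0324368.1 | CC[C@H]1C2=CCCCn3c([C@H]4C[C@@H](C)C(=O)O4)cc(c32)[C@H]2[C@@H]1OC(=O)[C@@H]2C | target

Total step count: 16.
Longest linear sequence: 14 (steps 1 to 12, 15 and 16).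

Steps most likely to fail

Step 7. The enol triflate may be lost by hydrolysis or elimination under hot carbonate before the palladium cycle turns over. The nitrogen may be alkenylated instead of C9a, or a second, intermolecular alkenylation at the free C3–H may lead to oligomers. The fallback forms the two bonds one at a time, cross-coupling first, and sets out from 13. Suzuki–Miyaura coupling with 1-(tert-butoxycarbonyl)pyrrol-2-ylboronic acid (Pd(PPh3)4, K3PO4, dioxane/H2O, 50 °C) should give, with retention of the alkene geometry, the N-Boc 2-alkenylpyrrole F1. NaOMe (cat.) in MeOH removes the carbamate to give the NH 2-alkenylpyrrole chloride F2. NaH and n-Bu4NI in DMF then close ring A by 7-exo-tet N-alkylation, which comes back to the route at 16.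

Step 11. The Lewis acid may trigger oligomerisation through the free C3–H or migration of C8=C9 towards C10 with loss of that stereocentre, or the lactone may simply be too weakly activated for the β-carbon of the pyrrole. The fallback replaces Lewis-acid activation by iminium activation and the lactone acceptor by an enal, and sets out from 17. Cross-metathesis with 4 (second-generation Hoveyda–Grubbs catalyst RuCl2(=CH-C6H4-2-O-i-Pr)(H2IMes), CH2Cl2, 40 °C) gives the γ-hydroxy enal F3. A chiral secondary-amine salt (5-benzyl-2,2,3-trimethylimidazolidin-4-one trifluoroacetate, in the enantiomer matched to C11) closes ring B by iminium-catalysed intramolecular Friedel–Crafts alkylation. The cis hydroxy aldehyde collapses to the cis-fused lactol F4, and oxidation with Ag2CO3 on Celite in toluene at reflux comes back to the route at 22.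

Step 16. Hydride transfer to the electron-rich, vinylogous-amide-like ketone may be sluggish. Ionisation of the pyrrolyl carbinol borate may cause over-reduction to the methylene compound, or the same ionisation may erode the C18 configuration. The fallback forms C18–C19 instead of reducing a ketone, makes step 15 unnecessary, and sets out from 24. Vilsmeier–Haack formylation (POCl3, DMF, 0 °C; aq. NaOAc) gives the C3 aldehyde F5. Enantioselective allylboration follows, using ethyl 2-[(4,4,5,5-tetramethyl-1,3,2-dioxaborolan-2-yl)methyl]prop-2-enoate and a chiral BINOL-derived phosphoric acid, in the enantiomer that delivers 18R. It gives the homoallylic hydroxy ester F6. That ester lactonises on treatment with a catalytic amount of 1,8-diazabicyclo[5.4.0]undec-7-ene to the α-methylene lactone F7. Hydrogenation with RhCl(PPh3)3 and H2 in benzene should reduce only the 1,1-disubstituted alkene, from the face opposite the pyrrole, to give the 18,20-cis lactone. This comes back to the route at 30.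

Further compounds
F1 | step 7 | N-Boc 2-alkenylpyrrole (C9–C9a formed; chloride intact) | CC[C@@H](/C(c1cccn1C(=O)OC(C)(C)C)=C/CCCCl)[C@@H](O[Si](C)(C)C(C)(C)C)/C=C/C
F2 | step 7 | NH 2-alkenylpyrrole chloride | CC[C@@H](/C(c1ccc[nH]1)=C/CCCCl)[C@@H](O[Si](C)(C)C(C)(C)C)/C=C/C
F3 | step 11 | γ-hydroxy enal | CC[C@@H](C1=CCCCn2cccc12)[C@@H](O)/C=C/C=O
F4 | step 11 | cis-fused lactol (C14 hemiacetal; anomers) | CC[C@H]1C2=CCCCn3ccc(c32)[C@H]2[C@@H]1OC(O)C2
F5 | step 16 | C3 aldehyde | CC[C@H]1C2=CCCCn3c(C=O)cc(c32)[C@H]2[C@@H]1OC(=O)[C@@H]2C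
F6 | step 16 | (18R)-homoallylic hydroxy ester | CC[C@H]1C2=CCCCn3c([C@H](O)CC(=C)C(=O)OCC)cc(c32)[C@H]2[C@@H]1OC(=O)[C@@H]2C
F7 | step 16 | (18R)-α-methylene lactone | CC[C@H]1C2=CCCCn3c([C@H]4CC(=C)C(=O)O4)cc(c32)[C@H]2[C@@H]1OC(=O)[C@@H]2C
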